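**Plan** (numbering: C1 = carboxyl C, C2 = stereocentre, C3=C4 = alkene, C5–C22 = the eighteen CH2 groups, then the phenol ring)
- Retrosynthesis: C1 acid ← CH2OTBS; cut C10–C11 (sp3–sp3) into a C1–C10 dienyl silyl ether and a C11–C22 aryl-dodecyl bromide; cut C4–C5 (sp2–sp3) to an (E)-alkenyl iodide plus hexa-1,5-diene; cut C22–aryl to an aryl Grignard reagent plus 1,12-dibromododecane.
- Forward chain assembly (no ring is formed): hydroxy ester → methyl alkyne → (E)-iodide → C1–C10 diene; aryl Grignard + dibromide → C11–C22 bromide; one-pot hydroboration/alkyl–alkyl Suzuki–Miyaura union; then alkyl desilylation, two-stage oxidation to the acid, and phenol release.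
- Enabling feature: the C5–C22 polymethylene chain between the trisubstituted C3=C4 alkene and the para-disubstituted benzene ring is unbranched and unfunctionalised, and the C9=C10 vinyl terminus of the left half is its only monosubstituted alkene, so 9-BBN marks C10 alone and an unactivated primary bromide at C11 completes the pair.
- Stereochemistry: C2 (R) comes from the chiral pool, methyl (S)-3-hydroxy-2-methylpropanoate; the descriptor switches S → R at step 3 only through a CIP priority change. C1 stays at the non-enolisable CH2OTBS level until the last oxidation.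
- Alkene geometry: E from syn-hydrozirconation of a methyl alkyne, then iodination and cross-coupling with retention.

Key step: step 8

Remark: (4-bromophenoxy)triisopropylsilane (12) is taken as a catalogue aryl bromide; TIPS is chosen on the phenol so that it outlasts the acid-catalysed removal of the alkyl TBS ether.

**Route**

Step 1
Reactants: 1 methyl (S)-3-hydroxy-2-methylpropanoate
Product: 2 methyl (S)-3-[(tert-butyldimethylsilyl)oxy]-2-methylpropanoate
Conditions: TBSCl, imidazole, CH2Cl2, 0 °C → rt
Reagents that add atoms: tert-butyldimethylsilyl chloride, CC(C)(C)[Si](C)(C)Cl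
Why: Imidazole-mediated silylation of a primary alcohol, which leaves the C2 centre untouched.

Step 2
Reactants: 2 methyl (S)-3-[(tert-butyldimethylsilyl)oxy]-2-methylpropanoate
Product: 3 (S)-3-[(tert-butyldimethylsilyl)oxy]-2-methylpropanal
Conditions: DIBAL-H (1.05 equiv), CH2Cl2, −78 °C; MeOH quench, aq. potassium sodium tartrate; used crude
Reagents that add atoms: none
Why: Partial ester reduction, in which the tetrahedral aluminium hemiacetal should persist at −78 °C and release the aldehyde only on work-up, so that the α-centre is not exposed to base.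

Step 3
Reactants: 3 (S)-3-[(tert-butyldimethylsilyl)oxy]-2-methylpropanal
Product: 4 (R)-tert-butyl[(4,4-dibromo-2-methylbut-3-en-1-yl)oxy]dimethylsilane
Conditions: CBr4, PPh3, CH2Cl2, 0 °C
Reagents that add atoms: carbon tetrabromide, BrC(Br)(Br)Br
Why: First stage of the Corey–Fuchs homologation, a Wittig-type dibromo-olefination with Ph3P=CBr2 that runs near neutrality at 0 °C and should therefore not epimerise the α-centre.

Step 4
Reactants: 4 (R)-tert-butyl[(4,4-dibromo-2-methylbut-3-en-1-yl)oxy]dimethylsilane
Product: 6 (R)-tert-butyldimethyl[(2-methylpent-3-yn-1-yl)oxy]silane, via lithium acetylide 5 (not isolated)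
Conditions: n-BuLi (2.2 equiv), THF, −78 °C; then MeI, −78 °C → rt
Reagents that add atoms: iodomethane, CI
Why: Second stage of the Corey–Fuchs homologation (Br/Li exchange, carbenoid 1,2-shift to the alkyne, deprotonation) followed by C-methylation of the acetylide, none of which touches the propargylic stereocentre.

Step 5
Reactants: 6 (R)-tert-butyldimethyl[(2-methylpent-3-yn-1-yl)oxy]silane
Product: 8 (R,E)-tert-butyl[(4-iodo-2-methylpent-3-en-1-yl)oxy]dimethylsilane, via alkenylzirconocene chloride 7 (not isolated)
Conditions: Cp2Zr(H)Cl (2 equiv), THF, 50 °C; then I2, 0 °C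
Reagents that add atoms: iodine, II
Why: Hydrozirconation adds Zr–H syn and, under equilibrating conditions, should place zirconium on the methyl-bearing alkyne carbon remote from the branched C2, and iodinolysis with retention then gives the iodide with iodine trans to C2 (E).

Step 6
Reactants: 8 (R,E)-tert-butyl[(4-iodo-2-methylpent-3-en-1-yl)oxy]dimethylsilane; 9 hexa-1,5-diene
Product: 11 (R,E)-tert-butyl[(2,4-dimethyldeca-3,9-dien-1-yl)oxy]dimethylsilane, via 9-(hex-5-en-1-yl)-9-BBN 10 (not isolated)
Conditions: 9 (5 equiv), 9-BBN, THF, 0 °C → rt, excess diene evaporated; then 8, PdCl2(dppf) (cat.), AsPh3 (cat.), Cs2CO3, DMF/THF/H2O, rt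
Reagents that add atoms: none
Why: B-alkyl Suzuki–Miyaura (sp2–sp3) coupling, in which excess diene should limit hydroboration to one terminus and the alkenyl iodide should couple with retention of the E geometry, forming C4–C5.

Step 7
Reactants: 12 (4-bromophenoxy)triisopropylsilane; 13 1,12-dibromododecane
Product: 15 [4-(12-bromododecyl)phenoxy]triisopropylsilane, via aryl Grignard reagent 14 (not isolated)
Conditions: 12, Mg, THF, rt → 40 °C; then added slowly to 13 (3 equiv), Li2CuCl4 (3 mol %), THF, −10 °C → rt
Reagents that add atoms: none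
Why: Copper-catalysed Grignard–primary alkyl bromide coupling (Kochi–Tamura type), in which the excess of dibromide should hold substitution to one chain end and the aryl TIPS ether is inert.

Step 8
Reactants: 11 (R,E)-tert-butyl[(2,4-dimethyldeca-3,9-dien-1-yl)oxy]dimethylsilane; 15 [4-(12-bromododecyl)phenoxy]triisopropylsilane
Product: 17 (R,E)-tert-butyl({2,4-dimethyl-22-[4-(triisopropylsilyloxy)phenyl]docos-3-en-1-yl}oxy)dimethylsilane, via B-alkyl-9-BBN 16 (not isolated)
Conditions: 11 (1.2 equiv), 9-BBN, THF, 0 °C → rt; then 15, Pd(OAc)2 (4 mol %), PCy3 (8 mol %), K3PO4·H2O (1.2 equiv), THF, rt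
Reagents that add atoms: none
Why: 9-BBN should add syn and anti-Markovnikov to the monosubstituted C9=C10 vinyl group only, because the trisubstituted, allylically branched C3=C4 alkene reacts far more slowly with this hindered borane. The primary B-alkyl-9-BBN, activated by K3PO4·H2O as a hydroxyborate, transmetalates to the alkyl–Pd(II) species formed by SN2-type oxidative addition of the unactivated primary C11–Br bond to electron-rich Pd(0)/PCy3, and reductive elimination forms the C10–C11 sp3–sp3 bond. The closest known reaction type is the room-temperature alkyl–alkyl Suzuki–Miyaura coupling of primary alkyl bromides bearing β-hydrogens with B-alkyl-9-BBN reagents. No ring is closed and no stereocentre is created. The step needs chemoselective hydroboration (terminal over trisubstituted alkene), cross-coupling in preference to β-hydride elimination, and integrity of C2 and the E alkene; these are secured respectively by the single unhindered vinyl terminus, by the bulky electron-rich phosphine, and by near-neutral room-temperature conditions with C1 held at the non-enolisable CH2OTBS level. Both silyl ethers should be inert to the mild phosphate base.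

Step 9
Reactants: 17 (R,E)-tert-butyl({2,4-dimethyl-22-[4-(triisopropylsilyloxy)phenyl]docos-3-en-1-yl}oxy)dimethylsilane
Product: 18 (R,E)-2,4-dimethyl-22-[4-(triisopropylsilyloxy)phenyl]docos-3-en-1-ol
Conditions: CSA (10 mol %), MeOH/CH2Cl2 (1:1), 0 °C
Reagents that add atoms: none
Why: Acid-catalysed methanolysis should cleave the primary alkyl TBS ether much faster than the bulkier aryl TIPS ether, which is comparatively stable to acid.

Step 10
Reactants: 18 (R,E)-2,4-dimethyl-22-[4-(triisopropylsilyloxy)phenyl]docos-3-en-1-ol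
Product: 19 (R,E)-2,4-dimethyl-22-[4-(triisopropylsilyloxy)phenyl]docos-3-enal
Conditions: Dess–Martin periodinane, NaHCO3, CH2Cl2, 0 °C → rt; used at once
Reagents that add atoms: none
Why: Dess–Martin oxidation under buffered, base-free conditions, where C2 should hold because a planar dienol would suffer A1,3 strain between the C4 methyl group and the C2 substituents and because the aldehyde is not stored.

Step 11
Reactants: 19 (R,E)-2,4-dimethyl-22-[4-(triisopropylsilyloxy)phenyl]docos-3-enal
Product: 20 (R,E)-2,4-dimethyl-22-[4-(triisopropylsilyloxy)phenyl]docos-3-enoic acid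
Conditions: NaClO2, NaH2PO4, 2-methyl-2-butene, t-BuOH/THF/H2O, 0 °C
Reagents that add atoms: sodium chlorite, [Na+].[O-]Cl=O
Why: Pinnick oxidation at about pH 4, in which 2-methyl-2-butene scavenges the hypochlorous acid so that the C3=C4 alkene and the silyl ether are spared and C2 is not enolised.

Step 12
Reactants: 20 (R,E)-2,4-dimethyl-22-[4-(triisopropylsilyloxy)phenyl]docos-3-enoic acid
Product: 21 elenic acid, (R,E)-22-(4-hydroxyphenyl)-2,4-dimethyldocos-3-enoic acid
Conditions: TBAF (3 equiv), THF, 0 °C → rt; cold dilute HCl work-up to pH 3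
Reagents that add atoms: none
Why: Fluoride-induced cleavage of the aryl silyl ether, during which the acid is present as its carboxylate and C2 is thereby protected from enolisation, and the brief cold acidic work-up should not lactonise the β,γ-unsaturated acid.

**Compound list**

1 | methyl (S)-3-hydroxy-2-methylpropanoate | COC(=O)[C@@H](C)CO | starting material
2 | methyl (S)-3-[(tert-butyldimethylsilyl)oxy]-2-methylpropanoate | COC(=O)[C@@H](C)CO[Si](C)(C)C(C)(C)C | intermediate
3 | (S)-3-[(tert-butyldimethylsilyl)oxy]-2-methylpropanal | O=C[C@@H](C)CO[Si](C)(C)C(C)(C)C | intermediate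
4 | (R)-tert-butyl[(4,4-dibromo-2-methylbut-3-en-1-yl)oxy]dimethylsilane | BrC(Br)=C[C@@H](C)CO[Si](C)(C)C(C)(C)C | intermediate
5 | lithium acetylide of (R)-tert-butyl[(2-methylbut-3-yn-1-yl)oxy]dimethylsilane | [Li]C#C[C@@H](C)CO[Si](C)(C)C(C)(C)C | intermediate (not isolated)
6 | (R)-tert-butyldimethyl[(2-methylpent-3-yn-1-yl)oxy]silane | CC#C[C@@H](C)CO[Si](C)(C)C(C)(C)C | intermediate
7 | (R,E)-[5-(tert-butyldimethylsilyloxy)-4-methylpent-2-en-2-yl]zirconocene chloride | C/C(=C\[C@@H](C)CO[Si](C)(C)C(C)(C)C)[Zr](Cl)(C1C=CC=C1)C1C=CC=C1 | intermediate (not isolated)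
8 | (R,E)-tert-butyl[(4-iodo-2-methylpent-3-en-1-yl)oxy]dimethylsilane | C/C(I)=C\[C@@H](C)CO[Si](C)(C)C(C)(C)C | intermediate
9 | hexa-1,5-diene | C=CCCC=C | starting material
10 | 9-(hex-5-en-1-yl)-9-borabicyclo[3.3.1]nonane | C=CCCCCB1C2CCCC1CCC2 | intermediate (not isolated)
11 | (R,E)-tert-butyl[(2,4-dimethyldeca-3,9-dien-1-yl)oxy]dimethylsilane | C/C(=C\[C@@H](C)CO[Si](C)(C)C(C)(C)C)CCCCC=C | intermediate
12 | (4-bromophenoxy)triisopropylsilane | CC(C)[Si](Oc1ccc(Br)cc1)(C(C)C)C(C)C | starting material
13 | 1,12-dibromododecane | BrCCCCCCCCCCCCBr | starting material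
14 | [4-(triisopropylsilyloxy)phenyl]magnesium bromide | CC(C)[Si](Oc1ccc([Mg]Br)cc1)(C(C)C)C(C)C | intermediate (not isolated)
15 | [4-(12-bromododecyl)phenoxy]triisopropylsilane | CC(C)[Si](Oc1ccc(CCCCCCCCCCCCBr)cc1)(C(C)C)C(C)C | intermediate
16 | 9-[(R,E)-10-(tert-butyldimethylsilyloxy)-7,9-dimethyldec-7-en-1-yl]-9-borabicyclo[3.3.1]nonane | C/C(=C\[C@@H](C)CO[Si](C)(C)C(C)(C)C)CCCCCCB1C2CCCC1CCC2 | intermediate (not isolated)
17 | (R,E)-tert-butyl({2,4-dimethyl-22-[4-(triisopropylsilyloxy)phenyl]docos-3-en-1-yl}oxy)dimethylsilane | C/C(=C\[C@@H](C)CO[Si](C)(C)C(C)(C)C)CCCCCCCCCCCCCCCCCCc1ccc(O[Si](C(C)C)(C(C)C)C(C)C)cc1 | intermediate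
18 | (R,E)-2,4-dimethyl-22-[4-(triisopropylsilyloxy)phenyl]docos-3-en-1-ol | C/C(=C\[C@@H](C)CO)CCCCCCCCCCCCCCCCCCc1ccc(O[Si](C(C)C)(C(C)C)C(C)C)cc1 | intermediate
19 | (R,E)-2,4-dimethyl-22-[4-(triisopropylsilyloxy)phenyl]docos-3-enal | C/C(=C\[C@@H](C)C=O)CCCCCCCCCCCCCCCCCCc1ccc(O[Si](C(C)C)(C(C)C)C(C)C)cc1 | intermediate
20 | (R,E)-2,4-dimethyl-22-[4-(triisopropylsilyloxy)phenyl]docos-3-enoic acid | C/C(=C\[C@@H](C)C(=O)O)CCCCCCCCCCCCCCCCCCc1ccc(O[Si](C(C)C)(C(C)C)C(C)C)cc1 | intermediate
21 | elenic acid, (R,E)-22-(4-hydroxyphenyl)-2,4-dimethyldocos-3-enoic acid | C/C(=C\[C@@H](C)C(=O)O)CCCCCCCCCCCCCCCCCCc1ccc(O)cc1 | target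

**Totals**

Total step count: 12. Longest linear sequence: 11 (steps 1–6 and 8–12); the right-hand branch is step 7.

**Steps most likely to fail and fallbacks**

Step 8. Oxidative addition of the unactivated primary bromide may be slow, so that β-hydride elimination from the alkyl–palladium intermediate or protodeboronation of the borane outruns formation of the C10–C11 bond. The fallback reverses the polarity and uses copper instead of palladium; it sets out from 11 and 15 and comes back at 17. Diene 11 would be hydroborated with 9-BBN and oxidised (NaBO3·4H2O) to the primary alcohol (R,E)-10-[(tert-butyldimethylsilyl)oxy]-7,9-dimethyldec-7-en-1-ol F1, which TsCl/pyridine should convert into the tosylate (R,E)-10-[(tert-butyldimethylsilyl)oxy]-7,9-dimethyldec-7-en-1-yl 4-methylbenzenesulfonate F2. Bromide 15 would be converted with magnesium in THF into {12-[4-(triisopropylsilyloxy)phenyl]dodecyl}magnesium bromide F3. Li2CuCl4-catalysed coupling of F3 with F2 (THF, −20 °C → rt) should form the same C10–C11 bond and give 17.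

Step 5. Regiocontrol of the hydrozirconation may be incomplete, with zirconium partly settling on the carbon next to C2, or the alkenylzirconium may be protonated before iodination, leaving isomeric iodides and alkenes that are hard to separate. The fallback sets the E alkene by a stabilised Wittig reaction instead; it sets out from aldehyde 3 and comes back at 11, replacing steps 3–6. Aldehyde 3 and ethyl 2-(triphenylphosphoranylidene)propanoate (CH2Cl2, rt → 40 °C) should give ethyl (R,E)-5-[(tert-butyldimethylsilyl)oxy]-2,4-dimethylpent-2-enoate F4. DIBAL-H (CH2Cl2, −78 °C) would reduce it to (R,E)-5-[(tert-butyldimethylsilyl)oxy]-2,4-dimethylpent-2-en-1-ol F5, and CBr4/PPh3 should give the allylic bromide (R,E)-[(5-bromo-2,4-dimethylpent-3-en-1-yl)oxy](tert-butyl)dimethylsilane F6. Li2CuCl4-catalysed SN2 coupling of F6 with pent-4-en-1-ylmagnesium bromide (THF, −78 → 0 °C) should then give 11.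

Step 7. Substitution may run on at both ends of the dibromide, and the aryl Grignard reagent may homocouple, so that the mono-bromide is obtained only as part of a mixture of non-polar products. The fallback makes the arene the electrophile under palladium catalysis; it sets out from 12 and comes back at 15. Commercial 12-bromododec-1-ene would be hydroborated with 9-BBN to 9-(12-bromododecyl)-9-borabicyclo[3.3.1]nonane F7, which should couple with aryl bromide 12 (PdCl2(dppf), K3PO4, THF/DMF/H2O, 50 °C) at the aryl C–Br bond in preference to the primary alkyl C–Br bond, giving 15.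

**Further compounds**

F1 | step 8 | (R,E)-10-[(tert-butyldimethylsilyl)oxy]-7,9-dimethyldec-7-en-1-ol | C/C(=C\[C@@H](C)CO[Si](C)(C)C(C)(C)C)CCCCCCO
F2 | step 8 | (R,E)-10-[(tert-butyldimethylsilyl)oxy]-7,9-dimethyldec-7-en-1-yl 4-methylbenzenesulfonate | C/C(=C\[C@@H](C)CO[Si](C)(C)C(C)(C)C)CCCCCCOS(=O)(=O)c1ccc(C)cc1
F3 | step 8 | {12-[4-(triisopropylsilyloxy)phenyl]dodecyl}magnesium bromide | CC(C)[Si](Oc1ccc(CCCCCCCCCCCC[Mg]Br)cc1)(C(C)C)C(C)C
F4 | step 5 | ethyl (R,E)-5-[(tert-butyldimethylsilyl)oxy]-2,4-dimethylpent-2-enoate | CCOC(=O)/C(C)=C/[C@@H](C)CO[Si](C)(C)C(C)(C)C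
F5 | step 5 | (R,E)-5-[(tert-butyldimethylsilyl)oxy]-2,4-dimethylpent-2-en-1-ol | OC/C(C)=C/[C@@H](C)CO[Si](C)(C)C(C)(C)C
F6 | step 5 | (R,E)-[(5-bromo-2,4-dimethylpent-3-en-1-yl)oxy](tert-butyl)dimethylsilane | BrC/C(C)=C/[C@@H](C)CO[Si](C)(C)C(C)(C)C
F7 | step 7 | 9-(12-bromododecyl)-9-borabicyclo[3.3.1]nonane | BrCCCCCCCCCCCCB1C2CCCC1CCC2
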